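**Assumption:** the target has no stereocentre and no stereogenic double bond, so it is achiral; no asymmetric step is needed and the structure is taken exactly as in the given SMILES.

**Retrosynthetic overview**
- Last: free the catechol from its bis-allyl ether; before that, close the oxepine (third and last ring formed) by intramolecular O-vinylation of the 2'-OH with a vinylic bromide on the C3 side chain.
- The pyranone ring (second ring formed) comes from cyclodehydration of a 2-alkylated 1,3-diketone; the C3 side chain is put on by C-alkylation with 1,2-dibromo-3-methylbut-2-ene.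
- Key C–C bond (flavone C2–C3): intermolecular crossed Claisen condensation of the ring A methyl ketone enolate with a ring B acyl imidazolide.
- Ring A ketone from phloroacetophenone: prenyl by para-Claisen–Cope, then the 2,2-dimethylpyran ring (first ring formed) by prenal annulation; one ortho oxygen stays as a MOM ether to fix the angular ring fusion.
- Ring B acid from protocatechualdehyde: allylation, Dakin oxidation, ortho-formylation, MOM protection, Pinnick oxidation.

**Route**

Step 1
Reactants: 1 3-methylbut-2-enal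
Product: 3 2-bromo-3-methylbut-2-enal, via dibromoaldehyde 2 (not isolated)
Conditions: Br2, CH2Cl2, −10 °C; then Et3N, 0 °C → rt
Reagents that add atoms: bromine, BrBr
Why: Bromine adds across the enal C=C and triethylamine then removes HBr by E1cB elimination (acidic α-H, tertiary β-bromide), the standard α-bromination of an enal.

Step 2
Reactants: 3 2-bromo-3-methylbut-2-enal
Product: 4 2-bromo-3-methylbut-2-en-1-ol
Conditions: NaBH4, MeOH, 0 °C
Reagents that add atoms: none
Why: Borohydride 1,2-reduction of the aldehyde leaves the vinylic bromide untouched.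

Step 3
Reactants: 4 2-bromo-3-methylbut-2-en-1-ol
Product: 5 1,2-dibromo-3-methylbut-2-ene
Conditions: CBr4, PPh3, CH2Cl2, 0 °C
Reagents that add atoms: carbon tetrabromide, BrC(Br)(Br)Br
Why: The Appel reaction converts the primary allylic alcohol to the bromide by SN2 under neutral conditions, and the vinylic bromide is inert.

Step 4
Reactants: 6 1-(2,4,6-trihydroxyphenyl)ethanone
Product: 7 1-[4-(tert-butyldimethylsilyloxy)-2,6-dihydroxyphenyl]ethanone
Conditions: TBSCl (1.05 equiv), imidazole, DMF, 0 °C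
Reagents that add atoms: tert-butyldimethylsilyl chloride, CC(C)(C)[Si](C)(C)Cl
Why: The para hydroxyl is the only one not hydrogen-bonded to the acetyl group and is the most acidic, so silylation is selective for it.

Step 5
Reactants: 7 1-[4-(tert-butyldimethylsilyloxy)-2,6-dihydroxyphenyl]ethanone
Product: 8 1-[4-(tert-butyldimethylsilyloxy)-2-hydroxy-6-(methoxymethoxy)phenyl]ethanone
Conditions: MOMCl (1.1 equiv), i-Pr2NEt, CH2Cl2, 0 °C → rt
Reagents that add atoms: chloromethyl methyl ether, COCCl
Why: The two ortho hydroxyls are equivalent, and after the first MOM etherification the remaining one is locked in a hydrogen bond to the ketone, so alkylation stops at the mono ether.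

Step 6
Reactants: 8 1-[4-(tert-butyldimethylsilyloxy)-2-hydroxy-6-(methoxymethoxy)phenyl]ethanone
Product: 9 1-[4-(tert-butyldimethylsilyloxy)-2-(methoxymethoxy)-6-(3-methylbut-2-enyloxy)phenyl]ethanone
Conditions: 3-methylbut-2-en-1-ol, PPh3, DIAD, THF, 0 °C → rt
Reagents that add atoms: 3-methylbut-2-en-1-ol, CC(C)=CCO
Why: Mitsunobu etherification alkylates the chelated phenol with the primary allylic alcohol under neutral conditions that spare the aryl silyl ether.

Step 7
Reactants: 9 1-[4-(tert-butyldimethylsilyloxy)-2-(methoxymethoxy)-6-(3-methylbut-2-enyloxy)phenyl]ethanone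
Product: 12 1-[4-(tert-butyldimethylsilyloxy)-6-hydroxy-2-(methoxymethoxy)-3-(3-methylbut-2-enyl)phenyl]ethanone, via ortho-dienone 10 (not isolated), via para-dienone 11 (not isolated)
Conditions: N,N-diethylaniline, 200 °C, sealed tube, Ar
Reagents that add atoms: none
Why: Aromatic Claisen rearrangement to the free ortho carbon followed by Cope rearrangement carries the allyl unit to the para carbon (between the MOM and silyl ethers) as a normal prenyl group, and tautomerisation restores the phenol (tandem para-Claisen–Cope, known for the bis-MOM analogue).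

Step 8
Reactants: 12 1-[4-(tert-butyldimethylsilyloxy)-6-hydroxy-2-(methoxymethoxy)-3-(3-methylbut-2-enyl)phenyl]ethanone
Product: 13 1-[4,6-dihydroxy-2-(methoxymethoxy)-3-(3-methylbut-2-enyl)phenyl]ethanone
Conditions: Bu4NF, AcOH, THF, 0 °C
Reagents that add atoms: none
Why: Buffered fluoride cleaves only the aryl silyl ether, leaving the MOM ether and the prenyl group intact.

Step 9
Reactants: 13 1-[4,6-dihydroxy-2-(methoxymethoxy)-3-(3-methylbut-2-enyl)phenyl]ethanone; 1 3-methylbut-2-enal
Product: 14 1-[5-hydroxy-7-(methoxymethoxy)-2,2-dimethyl-8-(3-methylbut-2-enyl)-2H-chromen-6-yl]ethanone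
Conditions: ethylenediammonium diacetate (10 mol%), toluene, reflux
Reagents that add atoms: none
Why: Amine-catalysed Knoevenagel-type condensation at the only free ring carbon gives an ortho-quinone methide that closes by 6π oxa-electrocyclisation through the non-chelated para oxygen, leaving the hydrogen-bonded ortho hydroxyl free as in resacetophenone chromenylations.

Step 10
Reactants: 15 3,4-dihydroxybenzaldehyde
Product: 16 3,4-bis(allyloxy)benzaldehyde
Conditions: allyl bromide, K2CO3, DMF, 60 °C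
Reagents that add atoms: allyl bromide, C=CCBr
Why: Williamson etherification of both phenols gives a catechol protection that is stable to base and acid and removable later without acid.

Step 11
Reactants: 16 3,4-bis(allyloxy)benzaldehyde
Product: 18 3,4-bis(allyloxy)phenol, via aryl formate 17 (not isolated)
Conditions: mCPBA, CH2Cl2, 0 °C → rt; then K2CO3 (cat.), MeOH, rt
Reagents that add atoms: 3-chloroperbenzoic acid, OOC(=O)c1cccc(Cl)c1
Why: Baeyer–Villiger (Dakin-type) oxidation with migration of the electron-rich aryl group is faster than epoxidation of the monosubstituted allyl alkenes, and methanolysis of the formate frees the phenol.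

Step 12
Reactants: 18 3,4-bis(allyloxy)phenol
Product: 19 4,5-bis(allyloxy)-2-hydroxybenzaldehyde
Conditions: MgCl2, Et3N, (CH2O)n, MeCN, reflux
Reagents that add atoms: paraformaldehyde (formaldehyde), C=O
Why: Magnesium-phenoxide-directed ortho-formylation goes to the less hindered ortho carbon (para to the 3-alkoxy group), which gives the 2-hydroxy-4,5-dialkoxy pattern.

Step 13
Reactants: 19 4,5-bis(allyloxy)-2-hydroxybenzaldehyde
Product: 20 4,5-bis(allyloxy)-2-(methoxymethoxy)benzaldehyde
Conditions: MOMCl, i-Pr2NEt, DMAP (cat.), CH2Cl2, 0 °C → rt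
Reagents that add atoms: chloromethyl methyl ether, COCCl
Why: Base-mediated MOM etherification masks the future 2'-OH so that only ring A can close the pyranone.

Step 14
Reactants: 20 4,5-bis(allyloxy)-2-(methoxymethoxy)benzaldehyde
Product: 21 4,5-bis(allyloxy)-2-(methoxymethoxy)benzoic acid
Conditions: NaClO2, NaH2PO4, 2-methylbut-2-ene, t-BuOH/H2O, rt
Reagents that add atoms: sodium chlorite, [Na+].[O-]Cl=O
Why: Pinnick oxidation is buffered and the alkene scavenger removes hypochlorite, so the allyl ethers and the MOM acetal survive.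

Step 15
Reactants: 21 4,5-bis(allyloxy)-2-(methoxymethoxy)benzoic acid
Product: 22 [4,5-bis(allyloxy)-2-(methoxymethoxy)phenyl](imidazol-1-yl)methanone
Conditions: 1,1'-carbonyldiimidazole, THF, rt
Reagents that add atoms: 1,1'-carbonyldiimidazole, O=C(n1ccnc1)n1ccnc1
Why: Acyl activation as the neutral imidazolide avoids the acid chloride, whose ortho MOM ether would attack it.

Step 16
Reactants: 14 1-[5-hydroxy-7-(methoxymethoxy)-2,2-dimethyl-8-(3-methylbut-2-enyl)-2H-chromen-6-yl]ethanone; 22 [4,5-bis(allyloxy)-2-(methoxymethoxy)phenyl](imidazol-1-yl)methanone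
Product: 23 1-[4,5-bis(allyloxy)-2-(methoxymethoxy)phenyl]-3-[5-hydroxy-7-(methoxymethoxy)-2,2-dimethyl-8-(3-methylbut-2-enyl)-2H-chromen-6-yl]propane-1,3-dione
Conditions: 14, LiN(SiMe3)2 (4 equiv), THF, −78 → −10 °C; then 22, −78 °C → rt; aq NH4Cl
Reagents that add atoms: none
Why: Intermolecular crossed Claisen condensation in which the lithium phenoxide–enolate of the methyl ketone is C-acylated by the acyl imidazolide (any O-acyl product is rearranged by the excess base to the same diketone) and the product is protected as its enolate.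

Step 17
Reactants: 23 the 1,3-diketone; 5 1,2-dibromo-3-methylbut-2-ene
Product: 24 2-(2-bromo-3-methylbut-2-enyl)-1-[4,5-bis(allyloxy)-2-(methoxymethoxy)phenyl]-3-[5-hydroxy-7-(methoxymethoxy)-2,2-dimethyl-8-(3-methylbut-2-enyl)-2H-chromen-6-yl]propane-1,3-dione (racemic)
Conditions: K2CO3, acetone, 45 °C
Reagents that add atoms: none
Why: The soft diketone enolate undergoes SN2 C-alkylation at the primary allylic bromide, while the vinylic bromide and the chelated phenol do not react.

Step 18
Reactants: 24 the alkylated 1,3-diketone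
Product: 26 2-[4,5-bis(allyloxy)-2-hydroxyphenyl]-3-(2-bromo-3-methylbut-2-enyl)-5-hydroxy-8,8-dimethyl-6-(3-methylbut-2-enyl)-4H,8H-pyrano[2,3-h]chromen-4-one, via bis-MOM flavone 25 (not isolated)
Conditions: PPTS (0.2 equiv), toluene, 80 °C; then 3 M HCl, MeOH/THF, 40 °C
Reagents that add atoms: none
Why: The only free phenol adds to the ring B ketone and the weak acid dehydrates this hemiketal before any MOM ether is cleaved, which fixes the angular ring fusion irreversibly, and methanolic HCl then removes both MOM acetals (cyclodehydration, then acetal solvolysis).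

Step 19
Reactants: 26 the 2',5-dihydroxy vinylic bromide
Product: 27 4',5'-di-O-allylisocycloheterophyllin
Conditions: CuI (20 mol%), 1,10-phenanthroline (40 mol%), Cs2CO3 (3 equiv), toluene, 110 °C, Ar
Reagents that add atoms: none
Why: Ullmann-type intramolecular O-vinylation in which the copper 2'-phenoxide inserts into the vinylic C–Br bond held next to it and reductive elimination closes the seven-membered exocyclic enol ether, while the chelated 5-OH cannot reach the bromide.

Step 20
Reactants: 27 4',5'-di-O-allylisocycloheterophyllin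
Product: 28 isocycloheterophyllin
Conditions: Pd(PPh3)4 (5 mol%), morpholine, THF, rt, Ar; pH 6 buffer work-up
Reagents that add atoms: none
Why: Allyl transfer to morpholine catalysed by zerovalent palladium (Tsuji–Trost deallylation) frees the catechol without acid, so the enol ether, the prenyl group and the chromene (whose ring C–O bond is not aligned for ionisation) survive.

**Compound list**

1 | 3-methylbut-2-enal (prenal) | CC(C)=CC=O | starting material
2 | 2,3-dibromo-3-methylbutanal (racemic, not isolated) | CC(C)(Br)C(Br)C=O | intermediate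
3 | 2-bromo-3-methylbut-2-enal | CC(C)=C(Br)C=O | intermediate
4 | 2-bromo-3-methylbut-2-en-1-ol | CC(C)=C(Br)CO | intermediate
5 | 1,2-dibromo-3-methylbut-2-ene | CC(C)=C(Br)CBr | intermediate
6 | 1-(2,4,6-trihydroxyphenyl)ethanone (phloroacetophenone) | CC(=O)c1c(O)cc(O)cc1O | starting material
7 | 1-[4-(tert-butyldimethylsilyloxy)-2,6-dihydroxyphenyl]ethanone | CC(=O)c1c(O)cc(O[Si](C)(C)C(C)(C)C)cc1O | intermediate
8 | 1-[4-(tert-butyldimethylsilyloxy)-2-hydroxy-6-(methoxymethoxy)phenyl]ethanone | CC(=O)c1c(O)cc(O[Si](C)(C)C(C)(C)C)cc1OCOC | intermediate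
9 | 1-[4-(tert-butyldimethylsilyloxy)-2-(methoxymethoxy)-6-(3-methylbut-2-enyloxy)phenyl]ethanone | CC(=O)c1c(OCC=C(C)C)cc(O[Si](C)(C)C(C)(C)C)cc1OCOC | intermediate
10 | 2-acetyl-5-(tert-butyldimethylsilyloxy)-3-(methoxymethoxy)-6-(2-methylbut-3-en-2-yl)cyclohexa-2,4-dien-1-one (racemic, not isolated) | CC(=O)C1=C(OCOC)C=C(O[Si](C)(C)C(C)(C)C)C(C(C)(C)C=C)C1=O | intermediate
11 | 2-acetyl-5-(tert-butyldimethylsilyloxy)-3-(methoxymethoxy)-4-(3-methylbut-2-enyl)cyclohexa-2,5-dien-1-one (racemic, not isolated) | CC(=O)C1=C(OCOC)C(CC=C(C)C)C(O[Si](C)(C)C(C)(C)C)=CC1=O | intermediate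
12 | 1-[4-(tert-butyldimethylsilyloxy)-6-hydroxy-2-(methoxymethoxy)-3-(3-methylbut-2-enyl)phenyl]ethanone | CC(=O)c1c(O)cc(O[Si](C)(C)C(C)(C)C)c(CC=C(C)C)c1OCOC | intermediate
13 | 1-[4,6-dihydroxy-2-(methoxymethoxy)-3-(3-methylbut-2-enyl)phenyl]ethanone | CC(=O)c1c(O)cc(O)c(CC=C(C)C)c1OCOC | intermediate
14 | 1-[5-hydroxy-7-(methoxymethoxy)-2,2-dimethyl-8-(3-methylbut-2-enyl)-2H-chromen-6-yl]ethanone | CC(=O)c1c(O)c2C=CC(C)(C)Oc2c(CC=C(C)C)c1OCOC | intermediate
15 | 3,4-dihydroxybenzaldehyde | O=Cc1ccc(O)c(O)c1 | starting material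
16 | 3,4-bis(allyloxy)benzaldehyde | C=CCOc1ccc(C=O)cc1OCC=C | intermediate
17 | 3,4-bis(allyloxy)phenyl formate (not isolated) | C=CCOc1ccc(OC=O)cc1OCC=C | intermediate
18 | 3,4-bis(allyloxy)phenol | C=CCOc1ccc(O)cc1OCC=C | intermediate
19 | 4,5-bis(allyloxy)-2-hydroxybenzaldehyde | O=Cc1cc(OCC=C)c(OCC=C)cc1O | intermediate
20 | 4,5-bis(allyloxy)-2-(methoxymethoxy)benzaldehyde | O=Cc1cc(OCC=C)c(OCC=C)cc1OCOC | intermediate
21 | 4,5-bis(allyloxy)-2-(methoxymethoxy)benzoic acid | OC(=O)c1cc(OCC=C)c(OCC=C)cc1OCOC | intermediate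
22 | [4,5-bis(allyloxy)-2-(methoxymethoxy)phenyl](imidazol-1-yl)methanone | O=C(c1cc(OCC=C)c(OCC=C)cc1OCOC)n1ccnc1 | intermediate
23 | 1-[4,5-bis(allyloxy)-2-(methoxymethoxy)phenyl]-3-[5-hydroxy-7-(methoxymethoxy)-2,2-dimethyl-8-(3-methylbut-2-enyl)-2H-chromen-6-yl]propane-1,3-dione (drawn as diketone, mainly enol) | O=C(CC(=O)c1c(O)c2C=CC(C)(C)Oc2c(CC=C(C)C)c1OCOC)c1cc(OCC=C)c(OCC=C)cc1OCOC | intermediate
24 | 2-(2-bromo-3-methylbut-2-enyl) derivative of 23 (racemic at C2, in equilibrium with its cyclic hemiketal) | O=C(C(CC(Br)=C(C)C)C(=O)c1c(O)c2C=CC(C)(C)Oc2c(CC=C(C)C)c1OCOC)c1cc(OCC=C)c(OCC=C)cc1OCOC | intermediate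
25 | 2-[4,5-bis(allyloxy)-2-(methoxymethoxy)phenyl]-3-(2-bromo-3-methylbut-2-enyl)-5-(methoxymethoxy)-8,8-dimethyl-6-(3-methylbut-2-enyl)-4H,8H-pyrano[2,3-h]chromen-4-one (not isolated) | COCOc1c(CC=C(C)C)c2OC(C)(C)C=Cc2c2oc(-c3cc(OCC=C)c(OCC=C)cc3OCOC)c(CC(Br)=C(C)C)c(=O)c12 | intermediate
26 | 2-[4,5-bis(allyloxy)-2-hydroxyphenyl]-3-(2-bromo-3-methylbut-2-enyl)-5-hydroxy-8,8-dimethyl-6-(3-methylbut-2-enyl)-4H,8H-pyrano[2,3-h]chromen-4-one | Oc1c(CC=C(C)C)c2OC(C)(C)C=Cc2c2oc(-c3cc(OCC=C)c(OCC=C)cc3O)c(CC(Br)=C(C)C)c(=O)c12 | intermediate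
27 | 4',5'-di-O-allylisocycloheterophyllin (oxepine closed, catechol as bis-allyl ether) | Oc1c(CC=C(C)C)c2OC(C)(C)C=Cc2c2oc3-c4cc(OCC=C)c(OCC=C)cc4OC(=C(C)C)Cc3c(=O)c12 | intermediate
28 | isocycloheterophyllin (achiral) | CC(C)=CCc1c2c(c3oc4c(c(=O)c3c1O)CC(=C(C)C)Oc1cc(O)c(O)cc1-4)C=CC(C)(C)O2 | target

**Totals**
Total step count: 20.
Longest linear sequence: 11 steps (6 → 28 through steps 4–9 and 16–20; equally 15 → 28 through steps 10–20).

**Three steps most likely to fail, with fallbacks**

Step 19 (seven-ring O-vinylation with a tetrasubstituted vinylic bromide). If the bromide-based coupling fails, reverse the coupling polarity and close the ring by an oxidative Chan–Lam etherification at room temperature. This fallback sets out from 23 (its alkylating agent is made from 4) and comes back at 27. Alcohol 4 is treated with t-BuLi (3 equiv, −78 °C) and then 2-isopropoxy-4,4,5,5-tetramethyl-1,3,2-dioxaborolane to give 3-methyl-2-(4,4,5,5-tetramethyl-1,3,2-dioxaborolan-2-yl)but-2-en-1-ol F1. Appel bromination (CBr4, PPh3) gives 2-(1-bromo-3-methylbut-2-en-2-yl)-4,4,5,5-tetramethyl-1,3,2-dioxaborolane F2. F2 alkylates 23 (K2CO3, acetone) to the boryl analogue of 24, the 2-(borylprenyl) diketone F3. The PPTS, then HCl/MeOH treatment of step 18 converts it to the boryl analogue of 26, the 2',5-dihydroxy alkenylboronate flavone F4. Cu(OAc)2 (2 equiv, divalent copper), pyridine, 4 Å molecular sieves, CH2Cl2 and air then couple the 2'-OH with the alkenyl–boron carbon to give 27.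

Step 7 (para-Claisen–Cope; the ortho product or cyclised by-products may compete). The fallback installs the prenyl group by cross-coupling after the chromene is made. It sets out from 8 and comes back at 14. Desilylation of 8 (Bu4NF, AcOH) gives 1-[2,4-dihydroxy-6-(methoxymethoxy)phenyl]ethanone F5. Annulation with 1 (ethylenediammonium diacetate, toluene, reflux) occurs at the carbon between the two free hydroxyls and gives 1-[5-hydroxy-7-(methoxymethoxy)-2,2-dimethyl-2H-chromen-6-yl]ethanone F6. NBS (CH2Cl2, −20 °C) brominates the only free aromatic carbon, para to the free phenol, to give 1-[8-bromo-5-hydroxy-7-(methoxymethoxy)-2,2-dimethyl-2H-chromen-6-yl]ethanone F7. Stille coupling with tributyl(3-methylbut-2-enyl)stannane (Pd(PPh3)4, DMF, 90 °C) delivers 14.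

Step 17 (C- versus O-alkylation of the hindered diketone). The fallback builds the pyranone first and alkylates C3 as a carbanion. It sets out from 23 and comes back at 25. PPTS in toluene at 80 °C cyclodehydrates 23 to 2-[4,5-bis(allyloxy)-2-(methoxymethoxy)phenyl]-5-(methoxymethoxy)-8,8-dimethyl-6-(3-methylbut-2-enyl)-4H,8H-pyrano[2,3-h]chromen-4-one F8. LiN(i-Pr)2 (THF, −78 °C) lithiates C3, and the 3-lithioflavone is alkylated with 5 to give 25, which is carried on with methanolic HCl as in step 18.

**Further compounds**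

F1 | step 19 | 3-methyl-2-(4,4,5,5-tetramethyl-1,3,2-dioxaborolan-2-yl)but-2-en-1-ol | CC(C)=C(CO)B1OC(C)(C)C(C)(C)O1
F2 | step 19 | 2-(1-bromo-3-methylbut-2-en-2-yl)-4,4,5,5-tetramethyl-1,3,2-dioxaborolane | CC(C)=C(CBr)B1OC(C)(C)C(C)(C)O1
F3 | step 19 | boryl analogue of 24: 2-[3-methyl-2-(pinacolboryl)but-2-enyl] derivative of 23 (racemic) | O=C(C(CC(=C(C)C)B1OC(C)(C)C(C)(C)O1)C(=O)c1c(O)c2C=CC(C)(C)Oc2c(CC=C(C)C)c1OCOC)c1cc(OCC=C)c(OCC=C)cc1OCOC
F4 | step 19 | boryl analogue of 26: 2-[4,5-bis(allyloxy)-2-hydroxyphenyl]-5-hydroxy-8,8-dimethyl-6-(3-methylbut-2-enyl)-3-[3-methyl-2-(pinacolboryl)but-2-enyl]-4H,8H-pyrano[2,3-h]chromen-4-one | Oc1c(CC=C(C)C)c2OC(C)(C)C=Cc2c2oc(-c3cc(OCC=C)c(OCC=C)cc3O)c(CC(=C(C)C)B3OC(C)(C)C(C)(C)O3)c(=O)c12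
F5 | step 7 | 1-[2,4-dihydroxy-6-(methoxymethoxy)phenyl]ethanone | CC(=O)c1c(O)cc(O)cc1OCOC
F6 | step 7 | 1-[5-hydroxy-7-(methoxymethoxy)-2,2-dimethyl-2H-chromen-6-yl]ethanone | CC(=O)c1c(O)c2C=CC(C)(C)Oc2cc1OCOC
F7 | step 7 | 1-[8-bromo-5-hydroxy-7-(methoxymethoxy)-2,2-dimethyl-2H-chromen-6-yl]ethanone | CC(=O)c1c(O)c2C=CC(C)(C)Oc2c(Br)c1OCOC
F8 | step 17 | 2-[4,5-bis(allyloxy)-2-(methoxymethoxy)phenyl]-5-(methoxymethoxy)-8,8-dimethyl-6-(3-methylbut-2-enyl)-4H,8H-pyrano[2,3-h]chromen-4-one | COCOc1c(CC=C(C)C)c2OC(C)(C)C=Cc2c2oc(-c3cc(OCC=C)c(OCC=C)cc3OCOC)cc(=O)c12
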